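A single reading cannot show the ochre flask passing 95%: beside 45% of right-handed substrate, the left-handed substrate must stand at 1.15%, less than the scatter of 1.5 percentage points. So I count instead.

in all of them: free catalyst 5 mol%
- ochre: left-handed substrate 0.20 M; right-handed substrate 0.20 M; partner 3 equiv (fed, over 20 min); the very flask that is asked about, followed so far
- red: left-handed substrate 0.10 M; right-handed substrate 0.10 M; partner 3 equiv (fed, over 20 min); run made earlier
- flask: left-handed substrate 0.20 M; right-handed substrate 0.20 M; partner 3.00 equiv (fed, over 20 min); time 2.5 h

| run | time / min | right-handed substrate / % | left-handed substrate / % |
|---|---|---|---|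
| ochre | 8.00 | 48 | 13 |
| ochre | 20.0 | 45 | 0 |
| ochre | 40.0 | 45 | 2 |
| ochre | 60.0 | 44 | 0 |
| red | 12.0 | 50 | 20 |
| red | 40.0 | 48 | 1 |
| red | 60.0 | 51 | 0 |
| red | 120 | 49 | 0 |

(scatter of a reading: 1.5 percentage points)

- free catalyst is single-handed; left-handed substrate and right-handed substrate are mirror images of each other, charged as a racemate, each of them at the stated concentration
- steps thought possible: partner + free catalyst + left-handed substrate -> free catalyst + left-handed product; partner + free catalyst + right-handed substrate -> free catalyst + right-handed product; 2 partner -> homo dimer; partner -> decomposed reagent; free catalyst -> spent catalyst

1. whether the excess of right-handed substrate over left-handed substrate among what is left of the two reaches 95% by 2.5 h (yes / no)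
2. the highest excess of right-handed substrate over left-handed substrate among what is left of the two up to 2.5 h

Call exposure the natural logarithm of a substrate's start over what is left of it. The wanted excess stands when the left-handed exposure leads the right-handed one by the required lead, the logarithm of one plus the excess over one minus the excess: 3.66.

Now the ladder of the ochre flask. Fastest is the left-handed substrate, with exposure 1.35 at 8.00 min. Partner enters steadily, so I let exposure grow with the square of time, and by my reckoning the lead arrives at 13.2 min, before the feed ends at 20 min. Slower is the right-handed substrate: its exposure at 20.0 min is 0.105, far less than the lead. Slowest is the stillness after that. Between 20.0 min and 60.0 min the right-handed substrate moves from 45% to 44%, less than the scatter.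

The forecast says yes, with a top of 99.7%, from a selectivity factor of at least about 75 and the view that “partner or catalyst is dead after the feed”.

The flask gives yes, with a top of >99.9%, on these steps:

    partner + free catalyst + left-handed substrate → free catalyst + left-handed product (k = 7.50 /M²/s)
    partner + free catalyst + right-handed substrate → free catalyst + right-handed product (k = 0.0430 /M²/s)
    2 partner → homo dimer (k = 0.00270 /M/s)
    partner → decomposed reagent (k = 0.00120 /s)
    free catalyst → spent catalyst (k = 5.00 × 10⁻⁶ /s)

The wanted excess comes at 13.5 min, with 49.0% of right-handed substrate left. That is a right-handed exposure of 0.0211, so the left-handed exposure then stands at 3.68. The red flask needs the same lead: its exposure, read as 0.916 at 12.0 min, grows by the square of time to 2.55 when its feed ends at 20 min, short of the 3.66.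

The readings come from a simulation with constants of no real substance, noise included.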